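The plan rests on the aryl ester bond O1–C8a of the lactone (dihydrocoumarin) ring, which lies next to the C2 carbonyl: removing that oxygen leaves a 3-phenylindan-1-one whose C3 is the future C4 stereocentre. A Baeyer–Villiger oxidation therefore turns the five-membered aryl ketone into the six-membered lactone in one operation, with oxygen placed only on C8a and the stereocentre untouched. The substrate is (3R)-4,6-bis(benzyloxy)-7-bromo-3-phenylindan-1-one, made by rhodium-catalysed asymmetric isomerisation of a propargylic alcohol. Its bromine marks C8 for the peracid-sensitive 3-arylpropanoyl ketone, which is added afterwards by Stille acetylation, acid-mediated chalcone formation and hydrogenation.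

Key step: step 4

Remarks on the chemistry (assumptions):
- In indanone 6 the migrating ring carbon C7a is meta to both benzyloxy groups (C4, C6), ortho to the bromine and para to C5–H. The ring expansion therefore cannot count on donor assistance and relies on the intrinsic aryl-over-methylene preference of 1-indanones.
- The sense of induction of the bisphosphine in step 3 is to be assigned on the first run; the antipode that gives the (3R) ketone is the one used.
- After step 4 only non-nucleophilic, non-basic conditions are used, because the aryl lactone opens readily with hydroxide, alkoxide or amines.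
- Species generated and consumed in one flask are numbered; catalyst-bound rhodium and palladium species are not.

Step 1
Reactants: 1 3,5-bis(benzyloxy)benzaldehyde
Product: 2 3,5-bis(benzyloxy)-2-bromobenzaldehyde
Conditions: NBS (1.05 equiv), MeCN, 0 °C to rt, dark
Reagents that add atoms: N-bromosuccinimide, O=C1CCC(=O)N1Br
Why: Electrophilic aromatic bromination should go to C2, which is para to one benzyloxy group and ortho to the other and less crowded than C4 between the two ethers, as is established for 3,5-dialkoxybenzaldehydes.

Step 2
Reactants: 2 3,5-bis(benzyloxy)-2-bromobenzaldehyde; 3 phenylacetylene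
Product: 5 rac-1-[3,5-bis(benzyloxy)-2-bromophenyl]-3-phenylprop-2-yn-1-ol, via lithium phenylacetylide 4 (not isolated)
Conditions: 3 (1.3 equiv), n-BuLi (1.2 equiv), THF, −78 °C; then 2, −78 to 0 °C; H2O
Reagents that add atoms: none
Why: 1,2-Addition of a preformed lithium acetylide to the aldehyde is fast at low temperature and spares the aryl bromide because no free butyllithium remains; the carbinol centre forms racemic, which is acceptable since step 3 erases it.

Step 3
Reactants: 5 rac-1-[3,5-bis(benzyloxy)-2-bromophenyl]-3-phenylprop-2-yn-1-ol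
Product: 6 (3R)-4,6-bis(benzyloxy)-7-bromo-3-phenylindan-1-one
Conditions: [Rh(OH)(cod)]2 (2.5 mol%), axially chiral biaryl bisphosphine of the BINAP/SEGPHOS type (5.5 mol%, antipode as in the remark), THF, 60 °C
Reagents that add atoms: none
Why: In this rhodium-catalysed asymmetric isomerisation of an α-arylpropargyl alcohol to a β-chiral indanone, β-hydride elimination from the rhodium alkoxide, syn hydrorhodation of the bound ynone and a 1,4-rhodium shift to the only free ortho carbon give an aryl-rhodium species, whose intramolecular conjugate addition to the enone closes the five-membered ring and sets C3 under control of the chiral bisphosphine, both enantiomers of 5 converging on one product.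

Step 4
Reactants: 6 (3R)-4,6-bis(benzyloxy)-7-bromo-3-phenylindan-1-one
Product: 8 (4R)-5,7-bis(benzyloxy)-8-bromo-4-phenylchroman-2-one, via Criegee adduct 7 (not isolated)
Conditions: mCPBA (2 equiv), TsOH·H2O (10 mol%), CH2Cl2, 0 °C to rt, dark; aq Na2SO3/NaHCO3
Reagents that add atoms: 3-chloroperbenzoic acid (mCPBA), O=C(OO)c1cccc(Cl)c1
Why: Acid-assisted addition of the peracid to the C1 carbonyl gives Criegee adduct 7, in which the C1–C7a bond, antiperiplanar to the O–O bond and aligned with the arene π-system because the peroxy oxygen sits out of the ring plane, shifts from carbon to oxygen as 3-chlorobenzoate leaves. The closest known reaction is the Baeyer–Villiger oxidation of 1-indanones, 3-phenyl-1-indanones included, to 3,4-dihydrocoumarins. The six-membered lactone is not closed end to end but arises by ring expansion: a 1,2-shift of C7a inserts oxygen into the five-membered ring and creates the O1–C8a bond. No stereocentre is formed; C3 of 6 becomes C4 of 8 with its configuration retained, since it is β to the carbonyl, remote from the migration terminus and not enolisable. The step needs aryl migration in preference to migration of the C2 methylene: C7a is meta to both benzyloxy groups and para to C5–H, so the selectivity rests on the intrinsic sp2-aryl over primary-alkyl aptitude seen with 1-indanones, helped by relief of the compression between the C7 bromine and the C1 substituents. It also needs the carbonyl to be oxidised before the dialkoxyarene, which the deactivating acyl and bromo substituents, the low temperature and the small excess of peracid should secure.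

Step 5
Reactants: 8 (4R)-5,7-bis(benzyloxy)-8-bromo-4-phenylchroman-2-one; 9 tributyl(1-ethoxyvinyl)stannane
Product: 11 (4R)-8-acetyl-5,7-bis(benzyloxy)-4-phenylchroman-2-one, via enol ether 10 (not isolated)
Conditions: Pd(PPh3)4 (5 mol%), toluene, 105 °C; then 1 M HCl, THF, rt
Reagents that add atoms: water, O
Why: Stille coupling of the aryl bromide with the α-alkoxyvinylstannane runs under neutral conditions that the aryl lactone tolerates, and dilute acid hydrolyses the enol ether to the methyl ketone much faster than it affects the lactone; C4 is not touched.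

Step 6
Reactants: 11 (4R)-8-acetyl-5,7-bis(benzyloxy)-4-phenylchroman-2-one; 12 4-(benzyloxy)benzaldehyde
Product: 14 (4R)-5,7-bis(benzyloxy)-8-[(2E)-3-(4-benzyloxyphenyl)prop-2-enoyl]-4-phenylchroman-2-one, via aldol adduct 13 (not isolated)
Conditions: BF3·OEt2 (1 equiv), 1,4-dioxane, rt
Reagents that add atoms: none
Why: The Lewis acid-mediated Claisen–Schmidt condensation (enolisation of the acetyl group, aldol addition, dehydration to the conjugated E-enone) avoids the hydroxide, alkoxide or amine bases that would open the aryl lactone, and should leave the benzyl ethers and C4 alone.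

Step 7
Reactants: 14 (4R)-5,7-bis(benzyloxy)-8-[(2E)-3-(4-benzyloxyphenyl)prop-2-enoyl]-4-phenylchroman-2-one
Product: 16 (4R)-5,7-dihydroxy-8-[3-(4-hydroxyphenyl)propanoyl]-4-phenylchroman-2-one, via saturated tribenzyl ether 15 (not isolated)
Conditions: H2 (1 atm), 10% Pd/C, EtOAc, rt
Reagents that add atoms: none
Why: Heterogeneous catalytic hydrogenation saturates the enone C=C and then hydrogenolyses the three benzyl ethers while the aryl ketone and the lactone should survive; the neutral, non-nucleophilic medium should keep the lactone on O1 (no acyl shift to the freed 5-OH) and leaves C4 unchanged.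

Compound list
1 | 3,5-bis(benzyloxy)benzaldehyde | O=Cc1cc(OCc2ccccc2)cc(OCc2ccccc2)c1 | starting material
2 | 3,5-bis(benzyloxy)-2-bromobenzaldehyde | O=Cc1cc(OCc2ccccc2)cc(OCc2ccccc2)c1Br | intermediate
3 | phenylacetylene | C#Cc1ccccc1 | starting material
4 | lithium phenylacetylide (formed in the flask) | [Li]C#Cc1ccccc1 | intermediate
5 | rac-1-[3,5-bis(benzyloxy)-2-bromophenyl]-3-phenylprop-2-yn-1-ol | OC(C#Cc1ccccc1)c1cc(OCc2ccccc2)cc(OCc2ccccc2)c1Br | intermediate
6 | (3R)-4,6-bis(benzyloxy)-7-bromo-3-phenylindan-1-one | O=C1C[C@H](c2ccccc2)c2c(OCc3ccccc3)cc(OCc3ccccc3)c(Br)c21 | intermediate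
7 | Criegee adduct, (3R)-4,6-bis(benzyloxy)-7-bromo-1-hydroxy-3-phenylindan-1-yl 3-chloroperbenzoate, both C1 epimers (formed in the flask) | OC1(OOC(=O)c2cccc(Cl)c2)C[C@H](c2ccccc2)c2c(OCc3ccccc3)cc(OCc3ccccc3)c(Br)c21 | intermediate
8 | (4R)-5,7-bis(benzyloxy)-8-bromo-4-phenylchroman-2-one | O=C1C[C@H](c2ccccc2)c2c(OCc3ccccc3)cc(OCc3ccccc3)c(Br)c2O1 | intermediate
9 | tributyl(1-ethoxyvinyl)stannane | CCCC[Sn](CCCC)(CCCC)C(=C)OCC | starting material
10 | (4R)-5,7-bis(benzyloxy)-8-(1-ethoxyvinyl)-4-phenylchroman-2-one (formed in the flask) | O=C1C[C@H](c2ccccc2)c2c(OCc3ccccc3)cc(OCc3ccccc3)c(C(=C)OCC)c2O1 | intermediate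
11 | (4R)-8-acetyl-5,7-bis(benzyloxy)-4-phenylchroman-2-one | O=C1C[C@H](c2ccccc2)c2c(OCc3ccccc3)cc(OCc3ccccc3)c(C(C)=O)c2O1 | intermediate
12 | 4-(benzyloxy)benzaldehyde | O=Cc1ccc(OCc2ccccc2)cc1 | starting material
13 | (4R)-5,7-bis(benzyloxy)-8-[3-(4-benzyloxyphenyl)-3-hydroxypropanoyl]-4-phenylchroman-2-one, both carbinol epimers (formed in the flask) | O=C1C[C@H](c2ccccc2)c2c(OCc3ccccc3)cc(OCc3ccccc3)c(C(=O)CC(O)c3ccc(OCc4ccccc4)cc3)c2O1 | intermediate
14 | (4R)-5,7-bis(benzyloxy)-8-[(2E)-3-(4-benzyloxyphenyl)prop-2-enoyl]-4-phenylchroman-2-one | O=C1C[C@H](c2ccccc2)c2c(OCc3ccccc3)cc(OCc3ccccc3)c(C(=O)/C=C/c3ccc(OCc4ccccc4)cc3)c2O1 | intermediate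
15 | (4R)-5,7-bis(benzyloxy)-8-[3-(4-benzyloxyphenyl)propanoyl]-4-phenylchroman-2-one (formed in the flask) | O=C1C[C@H](c2ccccc2)c2c(OCc3ccccc3)cc(OCc3ccccc3)c(C(=O)CCc3ccc(OCc4ccccc4)cc3)c2O1 | intermediate
16 | (4R)-5,7-dihydroxy-8-[3-(4-hydroxyphenyl)propanoyl]-4-phenylchroman-2-one | O=C1C[C@H](c2ccccc2)c2c(O)cc(O)c(C(=O)CCc3ccc(O)cc3)c2O1 | target

Total step count: 7
Longest linear sequence: 7 steps (1 to 16)

Steps most likely to fail

Step 4 (key step). The insertion may occur on the wrong side, by migration of the C2 methylene, because C7a has no ortho or para donor. The Criegee adduct may also form slowly at the bromine-flanked carbonyl, so that the peracid oxidises the dialkoxyarene first. The fallback sets out from 6 and returns at 8. Radical hydrodebromination (Bu3SnH, AIBN, toluene, 80 °C) should give (3R)-4,6-bis(benzyloxy)-3-phenylindan-1-one F1, whose carbonyl is unhindered and whose migrating carbon no longer carries an inductively withdrawing ortho substituent. Baeyer–Villiger oxidation under the conditions of step 4 should then give (4R)-5,7-bis(benzyloxy)-4-phenylchroman-2-one F2. NBS (MeCN, 0 °C) is expected to brominate C8, which is para to the C5 ether, ortho to the C7 ether and less crowded than C6 between two benzyloxy groups, to give 8. The site of bromination would have to be confirmed by 2D NMR.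

Step 3. Facial discrimination in the ring-closing arylrhodation may be poor, since the ortho bromine and the aryl-substituted alkyne lie at the edge of the usual substrates, and the sense of induction is not predictable beforehand. The fallback sets out from 5 and returns at 6. The same rhodium cascade run with a racemic bisphosphine (rac-BINAP) should give racemic 4,6-bis(benzyloxy)-7-bromo-3-phenylindan-1-one F3. Dehydrogenation with IBX (DMSO, 65 °C) should give 4,6-bis(benzyloxy)-7-bromo-3-phenyl-1H-inden-1-one F4. Oxazaborolidine-catalysed (CBS) borane reduction, with the catalyst antipode that leads to the R carbinol, should give (1R)-4,6-bis(benzyloxy)-7-bromo-3-phenyl-1H-inden-1-ol F5. An amine-mediated suprafacial 1,3-hydrogen shift (DABCO, Et3N, THF, 60 °C) then transfers the C1 configuration to C3 and delivers 6. Stereocontrol then rests on a reagent-controlled ketone reduction and a stereospecific rearrangement.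

Step 6. The Lewis acid may remove the benzyl group ortho to the ketone or promote Friedel–Crafts attack of the activated aldehyde on C6–H in place of clean condensation. The fallback sets out from 11 and returns at 14. The kinetic lithium enolate of the methyl ketone (LiHMDS, THF, −78 °C) is added to 12 and quenched cold to give aldol 13, this time isolated. MsCl/Et3N (CH2Cl2, 0 °C to rt) converts it into (4R)-5,7-bis(benzyloxy)-8-[3-(4-benzyloxyphenyl)-3-(methylsulfonyloxy)propanoyl]-4-phenylchroman-2-one F6, which eliminates in the same flask to the E-enone 14.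

Further compounds
F1 | step 4 | (3R)-4,6-bis(benzyloxy)-3-phenylindan-1-one | O=C1C[C@H](c2ccccc2)c2c(OCc3ccccc3)cc(OCc3ccccc3)cc21
F2 | step 4 | (4R)-5,7-bis(benzyloxy)-4-phenylchroman-2-one | O=C1C[C@H](c2ccccc2)c2c(OCc3ccccc3)cc(OCc3ccccc3)cc2O1
F3 | step 3 | racemic 4,6-bis(benzyloxy)-7-bromo-3-phenylindan-1-one | O=C1CC(c2ccccc2)c2c(OCc3ccccc3)cc(OCc3ccccc3)c(Br)c21
F4 | step 3 | 4,6-bis(benzyloxy)-7-bromo-3-phenyl-1H-inden-1-one | O=C1C=C(c2ccccc2)c2c(OCc3ccccc3)cc(OCc3ccccc3)c(Br)c21
F5 | step 3 | (1R)-4,6-bis(benzyloxy)-7-bromo-3-phenyl-1H-inden-1-ol | O[C@@H]1C=C(c2ccccc2)c2c(OCc3ccccc3)cc(OCc3ccccc3)c(Br)c21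
F6 | step 6 | (4R)-5,7-bis(benzyloxy)-8-[3-(4-benzyloxyphenyl)-3-(methylsulfonyloxy)propanoyl]-4-phenylchroman-2-one | O=C1C[C@H](c2ccccc2)c2c(OCc3ccccc3)cc(OCc3ccccc3)c(C(=O)CC(OS(C)(=O)=O)c3ccc(OCc4ccccc4)cc3)c2O1
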